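The target is an unbranched C28 acyl chain with no stereocentre and one spectator ring, the benzene ring of the benzyl ester. The saturated carbons C2–C28 offer no handle, so a temporary double bond is placed between C9 and C10, which splits the chain into commodity C10 and C20 terminal alkenes. Dec-9-enoic acid (1) is esterified with benzyl bromide (2) to the precursor, benzyl dec-9-enoate (3), whose terminal C9=C10 alkene lies seven methylenes from the ester. Ruthenium-catalysed cross-metathesis with excess icos-1-ene (4) joins C9 to C10 in one operation, releasing ethylene and giving benzyl octacos-9-enoate (5). Homogeneous hydrogenation that cannot cleave the benzylic C–O bond then gives benzyl octacosanoate (6).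

Key step: step 2

Remark: 5 is named and drawn as the E isomer expected to predominate; some Z isomer should accompany it and is carried forward unseparated, since both isomers give 6 on hydrogenation.

Step 1
Reactants: 1 dec-9-enoic acid; 2 benzyl bromide
Product: 3 benzyl dec-9-enoate
Conditions: K2CO3 (1.5 equiv), 2 (1.05 equiv), DMF, 23 °C
Reagents that add atoms: none
Why: Carboxylate O-alkylation (SN2) of the potassium salt of 1 by the reactive benzylic bromide in a dipolar aprotic solvent is a standard benzyl ester formation that leaves the remote terminal alkene untouched.

Step 2
Reactants: 3 benzyl dec-9-enoate; 4 icos-1-ene
Product: 5 benzyl (E)-octacos-9-enoate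
Conditions: 4 (3 equiv), second-generation Grubbs catalyst RuCl2(PCy3)(H2IMes)(=CHPh) (2 mol %), 1,4-benzoquinone (10 mol %), CH2Cl2, 40 °C, argon sweep; then ethyl vinyl ether
Reagents that add atoms: none
Why: Alkene cross-metathesis by the metallacyclobutane mechanism: the ruthenium alkylidene generated from RuCl2(PCy3)(H2IMes)(=CHPh) undergoes [2+2] cycloaddition with each terminal alkene and the ruthenacyclobutanes cyclorevert, so the C1–C9 alkylidene of 3 and the C2–C20 alkylidene of 4 are united as the C9=C10 bond (9 + 19 = 28 chain carbons) while both terminal CH2 groups depart as ethylene. The closest known reaction type is the ruthenium-catalysed cross-metathesis of two unhindered monosubstituted alkenes, familiar from ω-unsaturated fatty esters and linear α-olefins. No ring is closed and no stereocentre is formed; the geometry of the new alkene is immaterial because step 3 saturates it. The selectivity needed is cross-product over the two homodimers, and it should be secured by the threefold excess of inexpensive 4, by removal of ethylene in the argon stream, and by the fact that both homodimers are unhindered 1,2-disubstituted alkenes that re-enter the catalytic cycle. A second requirement, no double-bond migration before metathesis, which would yield chain-length homologues inseparable from the product, is addressed by the mild temperature, a short contact time and 1,4-benzoquinone as a trap for ruthenium hydrides. The hydrocarbon homodimer, monoester 5 and the diester homodimer differ stepwise in polarity and should separate on silica.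

Step 3
Reactants: 5 benzyl (E)-octacos-9-enoate
Product: 6 benzyl octacosanoate
Conditions: H2 (4 bar), RhCl(PPh3)3 (5 mol %), toluene/THF 1:1, 45 °C
Reagents that add atoms: none
Why: Homogeneous hydrogenation with RhCl(PPh3)3 proceeds by oxidative addition of H2 to monovalent rhodium, alkene insertion and reductive elimination, a pathway that saturates unhindered 1,2-disubstituted alkenes of either geometry but offers no route to benzylic C–O hydrogenolysis, so both isomers of 5 should converge on 6 with the benzyl ester intact.

Compound list
1 | dec-9-enoic acid | C=CCCCCCCCC(=O)O | starting material
2 | benzyl bromide | BrCc1ccccc1 | starting material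
3 | benzyl dec-9-enoate | C=CCCCCCCCC(=O)OCc1ccccc1 | intermediate
4 | icos-1-ene | CCCCCCCCCCCCCCCCCCC=C | starting material
5 | benzyl (E)-octacos-9-enoate (carried forward with its minor Z isomer) | CCCCCCCCCCCCCCCCCC/C=C/CCCCCCCC(=O)OCc1ccccc1 | intermediate
6 | benzyl octacosanoate | CCCCCCCCCCCCCCCCCCCCCCCCCCCC(=O)OCc1ccccc1 | target

Total step count: 3
Longest linear sequence: 3 steps (1 → 3 → 5 → 6)

Steps most likely to fail

1. Step 2. The ester partner may be diverted into its own homodimer by statistical partitioning, the catalyst may die early, or ruthenium hydrides may move the double bond before metathesis and so scramble the chain length by one carbon. The fallback abandons the temporary alkene and makes an sp3–sp3 bond one position further along the chain. It sets out from 3, which is hydroborated at the terminal carbon with 9-BBN (THF, 0 to 23 °C) to give benzyl 10-(9-borabicyclo[3.3.1]nonan-9-yl)decanoate F1, not isolated. This is coupled in the same flask with commercial 1-bromooctadecane (CCCCCCCCCCCCCCCCCCBr) by a B-alkyl Suzuki–Miyaura reaction using Pd(OAc)2 (4 mol %), PCy3 (8 mol %) and K3PO4·H2O in THF at 23 °C. These are known conditions for primary alkyl bromides bearing β-hydrogens, with zerovalent palladium formed in the flask, and they tolerate esters. The C10–C11 bond is formed (10 + 18 = 28 chain carbons) and the sequence comes back to the route at 6, so step 3 is no longer needed.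

2. Step 3. Saturation of the E-configured internal alkene may stall on RhCl(PPh3)3, leaving unsaturated ester that co-elutes with the product, or forcing the conditions may start to erode the benzyl group. The fallback gives up chemoselectivity. It sets out from 5, which is hydrogenated over Pd/C (10 wt % palladium on carbon) under H2 (1 bar) in EtOAc/THF at 40 °C. Alkene reduction and benzyl hydrogenolysis then occur together to give octacosanoic acid F2, which can be purified by crystallisation. F2 is re-esterified with 2 and K2CO3 in DMF at 70 °C, as in step 1, and the sequence comes back to the route at 6.

3. Step 1. O-Alkylation may be incomplete, or traces of benzyl bromide and DMF may be carried into step 2 and shorten the lifetime of the metathesis catalyst. The fallback reverses the polarity of ester formation. It sets out from 1, which undergoes Fischer esterification with benzyl alcohol (OCc1ccccc1, 1.5 equiv) and TsOH·H2O (5 mol %) in toluene at reflux with a Dean–Stark trap. It comes back to the route at 3, and no new compound is made (F0).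

Further compounds
F1 | step 2 | benzyl 10-(9-borabicyclo[3.3.1]nonan-9-yl)decanoate | O=C(OCc1ccccc1)CCCCCCCCCB1C2CCCC1CCC2
F2 | step 3 | octacosanoic acid | CCCCCCCCCCCCCCCCCCCCCCCCCCCC(=O)O
F0 | step 1 | none | none
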